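The constants used here were chosen freely, and the outcome is calculated.

In a one-step world, substrate and partner simply meet and give target, and we would have to count nothing but their meetings. This flask adds a partner that destroys itself and a target that feeds its own making.

| setting | birch | larch | ash | alder | oak |
|---|---|---|---|---|---|
| substrate | 1.2 mM | 2.5 mM | 5.0 mM | 10 mM | 20 mM |
| partner | 15.0 mM | 15.0 mM | 15.0 mM | 15.0 mM | 15.0 mM |
| time | 1.0 min | 1.0 min | 1.0 min | 1.0 min | 1.0 min |

- [target] at the end for birch, larch, ash, alder, oak, in this order
- how that number moves from the first to the last of them (falls, then rises / rises all the way / rises, then falls / hardly changes / falls all the way)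

    substrate + partner + target → 2 target (k1 = 1100 /M²/s)
    substrate + partner → target (k2 = 0.19 /M/s)
    2 partner → homo dimer (k3 = 1.4 /M/s)
    target ⇌ isomer of the product (K4 = 1.7, k4 = 0.45 /s)

1. Partner. In birch, at the start, partner goes to homo dimer 180 times as fast as it goes into the plain step. So in our reckoning we let dimerising set the fall of [partner], though that ratio belongs to birch at the start and the self-feeding step uses partner too, which we leave aside here. Summing [partner] over the minute gives an exposure of 0.449 M·s.

2. Isomer. In birch, target and isomer of the product relax with a half-life of 0.970 s, far shorter than the run, so we count 37.0 % of the product as target.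

3. The large part. In birch the plain step alone turns 8.54 % of the substrate, which gives 0.0380 mM of target.

4. The correction. The self-feeding step (autocatalysis) outruns the plain step once [target] passes 0.173 mM. Holding substrate at its charge, we need one quantity, the feedback number: self-feeding constant times substrate charged times exposure times target's share. Then [target] is that crossing level times (e to the feedback number, less 1).

5. Turning the substrate charge. Birch has a feedback number of 0.220 and gives 0.0424 mM, still below the crossing level. Larch has 0.458 and gives 0.100 mM. Ash has 0.916 and gives 0.259 mM. Alder has 1.83 and gives 0.905 mM. Oak has 3.66 and gives 6.55 mM, but that means 88.5 % of its substrate gone, which does not fit with holding substrate at its charge. We expect oak well below that figure, and a rise all the way.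

The forecast gave 0.041 mM, 0.095 mM, 0.235 mM, 0.7 mM and 2.05 mM, rises all the way, lower than ours at alder, holding that “the autocatalysis has not reversed the trend”.

The flasks give 0.0415 mM, 0.0978 mM, 0.249 mM, 0.777 mM and 2.45 mM, so the number rises all the way. Birch still holds 90.9 % of its substrate at the end. The feedback number reckons that too: dividing the birch target by its share and by the charge leaves 90.4 % of the substrate. The same step for ash, with its feedback number of 0.916, leaves 86.0 %, and ash holds 87.0 %.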